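**Assumption:** the target has no stereocentre or stereogenic axis, so no enantiocontrol is needed; 3-hydroxy-4,5-dimethoxybenzaldehyde and 2,3,4-trimethoxyphenol are taken as catalogue compounds.

**Retrosynthetic overview**
- The γ-pyrone ring is the only ring formed, and it is formed last: O1–C2 closure by 6-endo-dig oxa-Michael addition of an o-hydroxyaryl ynone, triggered by global desilylation.
- Key C4–C3 bond: a nucleophilic acyl carbon (the carbene-derived Breslow intermediate of the A-ring aldehyde) is joined to an electrophilic acetylenic carbon (a B-ring alkynyl(phenyl)iodonium salt).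
- The iodonium salt comes from the B-ring arylacetylene, made from 3-hydroxy-4,5-dimethoxybenzaldehyde by silylation and one-carbon homologation.
- The A-ring aldehyde comes from 2,3,4-trimethoxyphenol by ortho-formylation and silylation.
- Both benzene rings are bought; the two silyl groups fall off in the ring-closing step.

**Route**

Step 1
Reactants: 1 3-hydroxy-4,5-dimethoxybenzaldehyde
Product: 2 3,4-dimethoxy-5-[(triisopropylsilyl)oxy]benzaldehyde
Conditions: TIPSCl (1.2 equiv), imidazole (2.5 equiv), DMF, rt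
Reagents that add atoms: triisopropylsilyl chloride, CC(C)[Si](Cl)(C(C)C)C(C)C
Why: Imidazole-mediated O-silylation of a phenol; the aryl TIPS ether shields the phenol from the basic homologation and from iodine(III) in steps 2 and 3.

Step 2
Reactants: 2 3,4-dimethoxy-5-[(triisopropylsilyl)oxy]benzaldehyde
Product: 3 5-ethynyl-1,2-dimethoxy-3-[(triisopropylsilyl)oxy]benzene
Conditions: dimethyl (1-diazo-2-oxopropyl)phosphonate (1.3 equiv), K2CO3 (2 equiv), MeOH, 0 °C → rt
Reagents that add atoms: dimethyl (1-diazo-2-oxopropyl)phosphonate (Ohira–Bestmann reagent), CC(=O)C(=[N+]=[N-])P(=O)(OC)OC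
Why: Seyferth–Gilbert homologation in its Ohira–Bestmann form turns the non-enolisable aryl aldehyde into the terminal alkyne at rt, conditions a hindered aryl TIPS ether tolerates.

Step 3
Reactants: 3 5-ethynyl-1,2-dimethoxy-3-[(triisopropylsilyl)oxy]benzene
Product: 4 ({3,4-dimethoxy-5-[(triisopropylsilyl)oxy]phenyl}ethynyl)(phenyl)iodonium 4-methylbenzenesulfonate
Conditions: PhI(OH)OTs (1.0 equiv), 4 Å MS, CH2Cl2, rt, dark; Et2O trituration; use fresh
Reagents that add atoms: [hydroxy(tosyloxy)iodo]benzene (Koser's reagent), OI(OS(=O)(=O)c1ccccc1C)c1ccccc1 is not used; the correct reagent SMILES is OI(OS(=O)(=O)c1ccc(C)cc1)c1ccccc1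
Why: Koser-type ligand exchange at iodine(III) converts an arylacetylene C–H into an isolable alkynyl(phenyl)iodonium tosylate, making the alkyne terminus an electrophile.

Step 4
Reactants: 5 2,3,4-trimethoxyphenol
Product: 7 2-hydroxy-3,4,5-trimethoxybenzaldehyde, via salicyl alcohol 6 (not isolated)
Conditions: MgCl2 (1.5 equiv), Et3N (3.75 equiv), (CH2O)n (6.8 equiv), MeCN, reflux; then 1 M HCl
Reagents that add atoms: paraformaldehyde (formaldehyde), C=O
Why: Casnati–Skattebøl magnesium-mediated ortho-formylation delivers formaldehyde only to the single free ortho position, and the salicyl alkoxide is oxidised in situ by a second formaldehyde (Oppenauer-type hydride transfer).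

Step 5
Reactants: 7 2-hydroxy-3,4,5-trimethoxybenzaldehyde
Product: 8 2-[(tert-butyldimethylsilyl)oxy]-3,4,5-trimethoxybenzaldehyde
Conditions: TBSCl (1.3 equiv), imidazole (2.5 equiv), DMF, rt
Reagents that add atoms: tert-butyldimethylsilyl chloride, CC(C)(C)[Si](C)(C)Cl
Why: Imidazole-mediated silylation of the chelated salicylaldehyde OH; masking is needed because a free phenol(ate) would add to the alkynyliodonium salt and buffer away the carbene in step 6.

Step 6
Reactants: 8 2-[(tert-butyldimethylsilyl)oxy]-3,4,5-trimethoxybenzaldehyde; 4 ({3,4-dimethoxy-5-[(triisopropylsilyl)oxy]phenyl}ethynyl)(phenyl)iodonium 4-methylbenzenesulfonate (1.2 equiv)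
Product: 10 1-{2-[(tert-butyldimethylsilyl)oxy]-3,4,5-trimethoxyphenyl}-3-{3,4-dimethoxy-5-[(triisopropylsilyl)oxy]phenyl}prop-2-yn-1-one, via Breslow enaminol 9 (not isolated)
Conditions: 2-(pentafluorophenyl)-6,7-dihydro-5H-pyrrolo[2,1-c][1,2,4]triazol-2-ium tetrafluoroborate (10 mol%), TMEDA (1.5 equiv), toluene–CH2Cl2, −40 → −20 °C
Reagents that add atoms: none
Why: Proposed new method: the triazolylidene converts aldehyde 8 into Breslow enaminol 9, an acyl anion equivalent whose nucleophilic carbon displaces iodobenzene at the acetylenic carbon of 4 and then collapses to the ynone with release of the carbene, so the flavone C4–C3 bond is made from a nucleophilic acyl carbon and an electrophilic alkyne carbon; the closest known reaction type is the carbene-catalysed C–H alkynylation of (mostly heteroaryl) aldehydes with alkynyl(aryl)iodonium salts under amine base at −40 °C, here extended to an electron-rich ortho-siloxybenzaldehyde.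

Step 7
Reactants: 10 1-{2-[(tert-butyldimethylsilyl)oxy]-3,4,5-trimethoxyphenyl}-3-{3,4-dimethoxy-5-[(triisopropylsilyl)oxy]phenyl}prop-2-yn-1-one
Product: 12 2-(3-hydroxy-4,5-dimethoxyphenyl)-6,7,8-trimethoxy-4H-chromen-4-one, via desilylated ynone 11 (not isolated)
Conditions: spray-dried KF (4 equiv), 18-crown-6 (0.5 equiv), dry DMF (0.02 M), rt; then sat. aq. NH4Cl
Reagents that add atoms: none
Why: Fluoride cleaves both aryl silyl ethers and the A-ring phenoxide closes the pyranone by 6-endo-dig oxa-Michael addition; in aprotic medium the 5-exo (aurone) mode would give a non-stabilised vinyl anion and reverts, so the allenolate path to the flavone prevails, as known for o-siloxyaryl ynones with KF/18-crown-6 in DMF.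

**Compound list**

1 | 3-hydroxy-4,5-dimethoxybenzaldehyde | COc1cc(C=O)cc(O)c1OC | starting material
2 | 3,4-dimethoxy-5-[(triisopropylsilyl)oxy]benzaldehyde | COc1cc(C=O)cc(O[Si](C(C)C)(C(C)C)C(C)C)c1OC | intermediate
3 | 5-ethynyl-1,2-dimethoxy-3-[(triisopropylsilyl)oxy]benzene | COc1cc(C#C)cc(O[Si](C(C)C)(C(C)C)C(C)C)c1OC | intermediate
4 | ({3,4-dimethoxy-5-[(triisopropylsilyl)oxy]phenyl}ethynyl)(phenyl)iodonium 4-methylbenzenesulfonate | COc1cc(C#C[I+]c2ccccc2)cc(O[Si](C(C)C)(C(C)C)C(C)C)c1OC.Cc1ccc(S(=O)(=O)[O-])cc1 | intermediate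
5 | 2,3,4-trimethoxyphenol | COc1ccc(O)c(OC)c1OC | starting material
6 | 6-(hydroxymethyl)-2,3,4-trimethoxyphenol (salicyl alcohol, present as its magnesium salt) | COc1cc(CO)c(O)c(OC)c1OC | intermediate (not isolated)
7 | 2-hydroxy-3,4,5-trimethoxybenzaldehyde | COc1cc(C=O)c(O)c(OC)c1OC | intermediate
8 | 2-[(tert-butyldimethylsilyl)oxy]-3,4,5-trimethoxybenzaldehyde | COc1cc(C=O)c(O[Si](C)(C)C(C)(C)C)c(OC)c1OC | intermediate
9 | Breslow enaminol: {2-[(tert-butyldimethylsilyl)oxy]-3,4,5-trimethoxyphenyl}[2-(pentafluorophenyl)-2,5,6,7-tetrahydro-3H-pyrrolo[2,1-c][1,2,4]triazol-3-ylidene]methanol (enol geometry undefined) | OC(=C1N2CCCC2=NN1c1c(F)c(F)c(F)c(F)c1F)c1cc(OC)c(OC)c(OC)c1O[Si](C)(C)C(C)(C)C | intermediate (not isolated)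
10 | 1-{2-[(tert-butyldimethylsilyl)oxy]-3,4,5-trimethoxyphenyl}-3-{3,4-dimethoxy-5-[(triisopropylsilyl)oxy]phenyl}prop-2-yn-1-one | COc1cc(C(=O)C#Cc2cc(OC)c(OC)c(O[Si](C(C)C)(C(C)C)C(C)C)c2)c(O[Si](C)(C)C(C)(C)C)c(OC)c1OC | intermediate
11 | 1-(2-hydroxy-3,4,5-trimethoxyphenyl)-3-(3-hydroxy-4,5-dimethoxyphenyl)prop-2-yn-1-one (present as its potassium phenoxide) | COc1cc(C(=O)C#Cc2cc(OC)c(OC)c(O)c2)c(O)c(OC)c1OC | intermediate (not isolated)
12 | 2-(3-hydroxy-4,5-dimethoxyphenyl)-6,7,8-trimethoxy-4H-chromen-4-one (achiral) | COc1cc(-c2cc(=O)c3cc(OC)c(OC)c(OC)c3o2)cc(O)c1OC | target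

**Step count**

Total: 7 steps. Longest linear sequence: 5 steps (1, 2, 3, 6, 7); the A-ring branch is steps 4, 5, 6, 7.

**Steps most likely to fail, with fallbacks**

Step 6 is the main risk. The hindered, electron-rich aldehyde 8 may form its Breslow intermediate slowly, and the carbene or TMEDA may consume 4 first. The fallback sets out from 3 and 8 and returns at 10, making the same bond in normal polarity. Alkyne 3 is deprotonated with n-BuLi (THF, −78 °C) and added to 8, with a cold AcOH quench to forestall O-to-O silyl migration. This gives racemic 1-{2-[(tert-butyldimethylsilyl)oxy]-3,4,5-trimethoxyphenyl}-3-{3,4-dimethoxy-5-[(triisopropylsilyl)oxy]phenyl}prop-2-yn-1-ol F1, which activated MnO2 (CH2Cl2, rt) oxidises to ynone 10. Step 3 is then not needed.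

Step 3 is the second risk. Koser's reagent may attack the electron-rich arene, or give tosyloxyvinyl adducts, instead of exchanging cleanly at the alkyne C–H. The fallback sets out from 3 and returns at 4. Alkyne 3 is lithiated (n-BuLi, THF, −78 °C), trapped with 2-isopropoxy-4,4,5,5-tetramethyl-1,3,2-dioxaborolane and quenched with HCl in Et2O. This gives 2-({3,4-dimethoxy-5-[(triisopropylsilyl)oxy]phenyl}ethynyl)-4,4,5,5-tetramethyl-1,3,2-dioxaborolane F2. Its fast boron-to-iodine(III) exchange with PhI(OH)OTs (CH2Cl2, 0 °C → rt) delivers 4 without exposing the arene to the reagent for long.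

Step 7 is the third risk. Wet fluoride or a proton source may open the 5-exo channel to the aurone, and the B-ring phenoxide may add to a second ynone. The fallback sets out from 10 and returns at 12, fixing the ring size before the phenol is released. Et2NH (THF/EtOH, rt) adds to the ynone to give (E)-1-{2-[(tert-butyldimethylsilyl)oxy]-3,4,5-trimethoxyphenyl}-3-(diethylamino)-3-{3,4-dimethoxy-5-[(triisopropylsilyl)oxy]phenyl}prop-2-en-1-one F3. TBAF (THF, rt) then removes both silyl groups, and the A-ring phenoxide displaces diethylamine by addition–elimination at the amine-bearing carbon. Only six-membered closure is possible, giving 12.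

**Further compounds**

F1 | step 6 | 1-{2-[(tert-butyldimethylsilyl)oxy]-3,4,5-trimethoxyphenyl}-3-{3,4-dimethoxy-5-[(triisopropylsilyl)oxy]phenyl}prop-2-yn-1-ol (racemic) | COc1cc(C(O)C#Cc2cc(OC)c(OC)c(O[Si](C(C)C)(C(C)C)C(C)C)c2)c(O[Si](C)(C)C(C)(C)C)c(OC)c1OC
F2 | step 3 | 2-({3,4-dimethoxy-5-[(triisopropylsilyl)oxy]phenyl}ethynyl)-4,4,5,5-tetramethyl-1,3,2-dioxaborolane | COc1cc(C#CB2OC(C)(C)C(C)(C)O2)cc(O[Si](C(C)C)(C(C)C)C(C)C)c1OC
F3 | step 7 | (E)-1-{2-[(tert-butyldimethylsilyl)oxy]-3,4,5-trimethoxyphenyl}-3-(diethylamino)-3-{3,4-dimethoxy-5-[(triisopropylsilyl)oxy]phenyl}prop-2-en-1-one | CCN(CC)/C(=C/C(=O)c1cc(OC)c(OC)c(OC)c1O[Si](C)(C)C(C)(C)C)c1cc(OC)c(OC)c(O[Si](C(C)C)(C(C)C)C(C)C)c1
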